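The side chain on the benzene ring is disconnected at C4'–C5'. Its C2'=C3'(CH3)–C4'H2–C5'H(OH)–C6'=C7' segment is a 1,5-dien-3-ol, the product pattern of a [2,3]-Wittig rearrangement of a bis-allylic ether. In one operation the shift forms the C4'–C5' bond, breaks C2'–O, creates the E C2'=C3' alkene and transfers the C2' configuration to the C5' carbinol; no ring is formed. The precursor is the ether of (S)-1-aryl-3-methylbut-3-en-2-ol (phenol as triisopropylsilyl ether) with an (E,11'R) C5'–C12' allylic unit whose C12' oxygen is a triethylsilyl ether; both halves are made separately and joined by a Williamson reaction.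

Key step: step 14

Remarks on the chemistry:
- The side chain is numbered from the benzylic carbon C1' to the tertiary carbinol carbon C15'; Ar = 5-methoxy-3-methyl-2-(triisopropylsilyloxy)phenyl.
- On the envelope model (oxygen and C5' on one face of C2'–C3'–C4', CH2Ar outward, alkenyl group exo) the (2'S) ether gives the (5'R) carbinol and the E alkene. Step 6 must therefore leave the (S)-alcohol, which requires D-(−)-diisopropyl tartrate.
- The phenol carries the bulky triisopropylsilyl group so that it does not shift to the alkoxides of steps 13 and 14. The C12' triethylsilyl ether is inert to butyllithium and is the only silyl ether cleaved in step 16.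
- Aqueous quenches are written as water, and a spent metal reagent is entered as its simplest salt.

Step 1
Reactants: 1 4-methoxy-2-methylphenol; 2 allyl bromide
Product: 3 1-(allyloxy)-4-methoxy-2-methylbenzene
Conditions: K2CO3, acetone, reflux
Reagents that add atoms: none
Why: Williamson ether synthesis; the phenoxide is the only nucleophile and displaces the primary allylic bromide by SN2.

Step 2
Reactants: 3 1-(allyloxy)-4-methoxy-2-methylbenzene
Product: 5 2-allyl-4-methoxy-6-methylphenol, via ortho-dienone 4 (not isolated)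
Conditions: N,N-diethylaniline, 190 °C
Reagents that add atoms: none
Why: Aromatic Claisen rearrangement; the [3,3] shift can reach only the free ortho carbon, and the dienone tautomerises to the phenol.

Step 3
Reactants: 5 2-allyl-4-methoxy-6-methylphenol
Product: 6 (2-allyl-4-methoxy-6-methylphenoxy)triisopropylsilane
Conditions: i-Pr3SiOTf, 2,6-lutidine, CH2Cl2, 0 °C → rt
Reagents that add atoms: triisopropylsilyl trifluoromethanesulfonate, CC(C)[Si](OS(=O)(=O)C(F)(F)F)(C(C)C)C(C)C
Why: O-silylation; the silyl triflate is reactive enough for the 2,6-disubstituted phenol, and the hindered aryl silyl ether should withstand the later alkoxides and butyllithium.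

Step 4
Reactants: 6 (2-allyl-4-methoxy-6-methylphenoxy)triisopropylsilane
Product: 8 2-Ar-acetaldehyde, via ozonide 7 (not isolated)
Conditions: O3, CH2Cl2, −78 °C, stopped at first excess of ozone; then PPh3, −78 °C → rt
Reagents that add atoms: ozone, [O-][O+]=O
Why: Ozonolysis with reductive work-up; the terminal alkene reacts far faster than the arene, and the sensitive arylacetaldehyde is used crude.

Step 5
Reactants: 8 2-Ar-acetaldehyde; 9 isopropenylmagnesium bromide
Product: 10 rac-1-Ar-3-methylbut-3-en-2-ol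
Conditions: THF, −78 °C; then H2O
Reagents that add atoms: none
Why: Grignard 1,2-addition, which at low temperature should outrun enolisation of the aldehyde; the C2' centre forms as a racemate.

Step 6
Reactants: 10 rac-1-Ar-3-methylbut-3-en-2-ol
Product: 11 (S)-1-Ar-3-methylbut-3-en-2-ol
Conditions: Ti(OiPr)4 (15 mol%), D-(−)-diisopropyl tartrate (20 mol%), t-BuOOH (0.6 equiv), 4 Å MS, CH2Cl2, −20 °C
Reagents that add atoms: none
Why: Sharpless kinetic resolution; with the D-(−)-tartrate the (R)-enantiomer of this 2-substituted allylic carbinol is epoxidised much faster, so the (S)-alcohol is recovered and separated from the epoxy alcohol by chromatography.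

Step 7
Reactants: 12 hept-6-ynoic acid; 13 (R)-4-benzyloxazolidin-2-one
Product: 15 (R)-4-benzyl-3-(hept-6-ynoyl)oxazolidin-2-one, via mixed pivalic anhydride 14 (not isolated)
Conditions: t-BuCOCl, Et3N, THF, −20 °C; then 13, LiCl, rt
Reagents that add atoms: none
Why: N-acylation of the oxazolidinone through the mixed anhydride; the hindered pivaloyl carbonyl directs attack to the heptynoyl carbonyl.

Step 8
Reactants: 15 (R)-4-benzyl-3-(hept-6-ynoyl)oxazolidin-2-one
Product: 17 (R)-4-benzyl-3-[(R)-2-methylhept-6-ynoyl]oxazolidin-2-one, via sodium enolate 16 (not isolated)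
Conditions: NaN(SiMe3)2 (1.1 equiv), THF, −78 °C; then MeI, −78 °C
Reagents that add atoms: iodomethane, CI
Why: Evans asymmetric alkylation; the chelated Z-enolate is methylated on the face away from the benzyl group, which sets the (R) centre that becomes C11', and the minor diastereomer is removed by chromatography.

Step 9
Reactants: 17 (R)-4-benzyl-3-[(R)-2-methylhept-6-ynoyl]oxazolidin-2-one
Product: 18 (R)-2-methylhept-6-yn-1-ol
Conditions: LiBH4, THF, 0 °C → rt; then H2O
Reagents that add atoms: none
Why: Reductive cleavage of the N-acyl oxazolidinone with LiBH4 gives the primary alcohol without touching the α-centre or the alkyne, and the auxiliary is recovered.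

Step 10
Reactants: 18 (R)-2-methylhept-6-yn-1-ol
Product: 19 triethyl{[(2R)-2-methylhept-6-yn-1-yl]oxy}silane
Conditions: Et3SiCl, imidazole, CH2Cl2, 0 °C
Reagents that add atoms: chlorotriethylsilane, CC[Si](Cl)(CC)CC
Why: Silylation of the primary alcohol; the triethylsilyl ether is stable to the bases that follow and can later be removed selectively.

Step 11
Reactants: 19 triethyl{[(2R)-2-methylhept-6-yn-1-yl]oxy}silane
Product: 22 (2E,7R)-3,7-dimethyl-8-(triethylsilyloxy)oct-2-en-1-ol, via alkenylalane 20 (not isolated), via lithium alanate 21 (not isolated)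
Conditions: Me3Al, Cp2ZrCl2 (20 mol%), CH2Cl2, 0 °C → rt; then n-BuLi, THF/hexane, −78 → 0 °C; then (CH2O)n, rt; then H2O
Reagents that add atoms: trimethylaluminium, C[Al](C)C; paraformaldehyde (formaldehyde units), C=O
Why: Negishi zirconium-catalysed carboalumination adds methyl and aluminium syn with methyl on the internal carbon, and hydroxymethylation of the alanate proceeds with retention, so the E trisubstituted alkene C6'=C7' is fixed.

Step 12
Reactants: 22 (2E,7R)-3,7-dimethyl-8-(triethylsilyloxy)oct-2-en-1-ol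
Product: 24 {[(2R,6E)-8-bromo-2,6-dimethyloct-6-en-1-yl]oxy}triethylsilane, via allylic mesylate 23 (not isolated)
Conditions: MeSO2Cl, Et3N, CH2Cl2, −40 °C; then LiBr, THF, 0 °C
Reagents that add atoms: lithium bromide, [Li+].[Br-]
Why: Mesylation followed by SN2 displacement with bromide at the primary allylic carbon; the conditions are not acidic, so the silyl ether and the alkene geometry are kept.

Step 13
Reactants: 11 (S)-1-Ar-3-methylbut-3-en-2-ol; 24 {[(2R,6E)-8-bromo-2,6-dimethyloct-6-en-1-yl]oxy}triethylsilane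
Product: 26 bis-allylic ether (2'S,6'E,11'R) of 11 with the C5'–C12' unit, via sodium alkoxide 25 (not isolated)
Conditions: NaH, THF/DMF, 0 °C; then 24, Bu4NI (cat.), 0 °C → rt
Reagents that add atoms: none
Why: Williamson ether synthesis; the alkoxide attacks the primary allylic bromide by SN2, and the C2' configuration is kept because its C–O bond is not broken.

Step 14
Reactants: 26 bis-allylic ether (2'S,6'E,11'R)
Product: 28 (2'E,5'R,6'E,11'R)-1'-Ar-5'-hydroxy-12'-(triethylsilyloxy) dienol, via lithiated ether 27 (not isolated)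
Conditions: n-BuLi, THF, −78 → −40 °C; then H2O, −78 °C
Reagents that add atoms: none
Why: n-BuLi removes a proton from the C5' OCH2 group, and the resulting α-oxy allyllithium 27 undergoes a concerted suprafacial [2,3]-sigmatropic shift through a five-membered envelope transition state in which C5' bonds to the C4' methylene terminus while the C2'–O bond breaks and the C2'=C3' alkene forms. The closest known reaction type is the [2,3]-Wittig rearrangement of unsymmetrical bis-allylic ethers to 1,5-dien-3-ols, including ethers lithiated on a γ,γ-dialkylallyl unit. No ring is closed, the five-membered array being only the transition state. The single new stereocentre C5' is controlled by the C2' centre of the ether: oxygen and C5' stay on one face of the C2'–C3'–C4' unit, CH2Ar sits pseudo-equatorial and the C6'=C7' alkenyl group exo, away from the C3' methyl, so the (2'S) ether gives the (5'R) carbinol. The step needs lithiation at C5' and not at C2', secured because C2'–H is a hindered tertiary methine, and it needs E geometry, secured by the pseudo-equatorial CH2Ar in the product-like transition state of the stabilised anion. Quenching cold keeps the lithium alkoxide of the 1,5-dien-3-ol from an anionic oxy-Cope shift and limits the competing [1,2]-shift.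

Step 15
Reactants: 28 (2'E,5'R,6'E,11'R)-dienol
Product: 29 5'-O-tert-butyldimethylsilyl ether of 28
Conditions: t-BuMe2SiOTf, 2,6-lutidine, CH2Cl2, −78 °C
Reagents that add atoms: tert-butyldimethylsilyl trifluoromethanesulfonate, CC(C)(C)[Si](C)(C)OS(=O)(=O)C(F)(F)F
Why: Silylation of the secondary allylic alcohol under basic conditions, which leave the primary triethylsilyl ether and both alkenes untouched.

Step 16
Reactants: 29 5'-O-tert-butyldimethylsilyl ether
Product: 30 12'-alcohol (5'-OTBS and aryl OTIPS kept)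
Conditions: pyridinium p-toluenesulfonate (cat.), MeOH/CH2Cl2, 0 °C
Reagents that add atoms: none
Why: Acid-catalysed methanolysis of a silyl ether; the primary triethylsilyl ether is cleaved far faster than the secondary tert-butyldimethylsilyl ether and the aryl triisopropylsilyl ether.

Step 17
Reactants: 30 12'-alcohol
Product: 31 12'-aldehyde
Conditions: Dess–Martin periodinane, NaHCO3, CH2Cl2, 0 °C → rt
Reagents that add atoms: none
Why: Dess–Martin oxidation; the buffered, non-basic conditions should give the α-branched aldehyde without epimerising C11'.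

Step 18
Reactants: 31 12'-aldehyde; 32 2-methylbut-3-yn-2-ol
Product: 34 12',15'-diol with C13'≡C14' alkyne (12'-epimers), via dilithio alkynolate 33 (not isolated)
Conditions: 32, n-BuLi (2 equiv per 32), THF, −78 → 0 °C; then 31, −78 °C; then H2O
Reagents that add atoms: none
Why: 1,2-addition of a lithium acetylide to the aldehyde; the acetylide is weakly basic, so C11' should not epimerise, and the new C12' centre is formed without control because it is oxidised in step 20.

Step 19
Reactants: 34 12',15'-diol with C13'≡C14' alkyne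
Product: 35 (13'E)-12',15'-diol
Conditions: NaAlH2(OCH2CH2OMe)2, THF, 0 °C → rt; then H2O
Reagents that add atoms: none
Why: Hydroxyl-directed trans-hydroalumination of a propargylic alcohol followed by protonolysis gives only the E alkene; silyl ethers and isolated alkenes are inert.

Step 20
Reactants: 35 (13'E)-12',15'-diol
Product: 36 (13'E)-enone with free 15'-hydroxyl (5'-OTBS and aryl OTIPS kept)
Conditions: Dess–Martin periodinane, NaHCO3, CH2Cl2, 0 °C
Reagents that add atoms: none
Why: Dess–Martin oxidation of the secondary allylic alcohol; the tertiary carbinol cannot be oxidised and the mild conditions keep C11' intact.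

Step 21
Reactants: 36 (13'E)-enone
Product: 37 CNP0214110.1
Conditions: Bu4NF, AcOH (1:1), THF, 0 °C → rt
Reagents that add atoms: none
Why: Fluoride desilylation; buffering with acetic acid keeps the medium near neutral, so the aryl and secondary silyl ethers should be cleaved without epimerising C11' or cyclising the phenol onto the C2'=C3' alkene.

Compound list
1 | 4-methoxy-2-methylphenol | COc1ccc(O)c(C)c1 | starting material
2 | allyl bromide | C=CCBr | starting material
3 | 1-(allyloxy)-4-methoxy-2-methylbenzene | COc1ccc(OCC=C)c(C)c1 | intermediate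
4 | 6-allyl-4-methoxy-2-methylcyclohexa-2,4-dien-1-one (ortho-dienone, not isolated) | COC1=CC(CC=C)C(=O)C(C)=C1 | intermediate
5 | 2-allyl-4-methoxy-6-methylphenol | COc1cc(C)c(O)c(CC=C)c1 | intermediate
6 | (2-allyl-4-methoxy-6-methylphenoxy)triisopropylsilane | COc1cc(C)c(O[Si](C(C)C)(C(C)C)C(C)C)c(CC=C)c1 | intermediate
7 | 3-(Ar-methyl)-1,2,4-trioxolane (ozonide, not isolated) | COc1cc(C)c(O[Si](C(C)C)(C(C)C)C(C)C)c(CC2OCOO2)c1 | intermediate
8 | 2-[5-methoxy-3-methyl-2-(triisopropylsilyloxy)phenyl]acetaldehyde | COc1cc(C)c(O[Si](C(C)C)(C(C)C)C(C)C)c(CC=O)c1 | intermediate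
9 | isopropenylmagnesium bromide | CC(=C)[Mg]Br | starting material
10 | rac-1-[5-methoxy-3-methyl-2-(triisopropylsilyloxy)phenyl]-3-methylbut-3-en-2-ol | COc1cc(C)c(O[Si](C(C)C)(C(C)C)C(C)C)c(CC(O)C(C)=C)c1 | intermediate
11 | (S)-1-[5-methoxy-3-methyl-2-(triisopropylsilyloxy)phenyl]-3-methylbut-3-en-2-ol | COc1cc(C)c(O[Si](C(C)C)(C(C)C)C(C)C)c(C[C@H](O)C(C)=C)c1 | intermediate
12 | hept-6-ynoic acid | C#CCCCCC(=O)O | starting material
13 | (R)-4-benzyloxazolidin-2-one | O=C1N[C@H](Cc2ccccc2)CO1 | starting material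
14 | hept-6-ynoic pivalic anhydride (not isolated) | C#CCCCCC(=O)OC(=O)C(C)(C)C | intermediate
15 | (R)-4-benzyl-3-(hept-6-ynoyl)oxazolidin-2-one | C#CCCCCC(=O)N1[C@H](Cc2ccccc2)COC1=O | intermediate
16 | sodium (Z)-enolate of 15 (not isolated) | C#CCCC/C=C(\O[Na])N1[C@H](Cc2ccccc2)COC1=O | intermediate
17 | (R)-4-benzyl-3-[(R)-2-methylhept-6-ynoyl]oxazolidin-2-one | C#CCCC[C@@H](C)C(=O)N1[C@H](Cc2ccccc2)COC1=O | intermediate
18 | (R)-2-methylhept-6-yn-1-ol | C#CCCC[C@@H](C)CO | intermediate
19 | triethyl{[(2R)-2-methylhept-6-yn-1-yl]oxy}silane | C#CCCC[C@@H](C)CO[Si](CC)(CC)CC | intermediate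
20 | dimethyl[(1E,6R)-2,6-dimethyl-7-(triethylsilyloxy)hept-1-en-1-yl]alane (not isolated) | C[Al](C)/C=C(\C)CCC[C@@H](C)CO[Si](CC)(CC)CC | intermediate
21 | lithium butyl(dimethyl)[(1E,6R)-2,6-dimethyl-7-(triethylsilyloxy)hept-1-en-1-yl]alanate (not isolated) | [Li+].CCCC[Al-](C)(C)/C=C(\C)CCC[C@@H](C)CO[Si](CC)(CC)CC | intermediate
22 | (2E,7R)-3,7-dimethyl-8-(triethylsilyloxy)oct-2-en-1-ol | OC/C=C(\C)CCC[C@@H](C)CO[Si](CC)(CC)CC | intermediate
23 | (2E,7R)-3,7-dimethyl-8-(triethylsilyloxy)oct-2-en-1-yl methanesulfonate (not isolated) | CS(=O)(=O)OC/C=C(\C)CCC[C@@H](C)CO[Si](CC)(CC)CC | intermediate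
24 | {[(2R,6E)-8-bromo-2,6-dimethyloct-6-en-1-yl]oxy}triethylsilane | BrC/C=C(\C)CCC[C@@H](C)CO[Si](CC)(CC)CC | intermediate
25 | sodium alkoxide of 11 (not isolated) | COc1cc(C)c(O[Si](C(C)C)(C(C)C)C(C)C)c(C[C@H](O[Na])C(C)=C)c1 | intermediate
26 | bis-allylic ether: (2'S)-1-Ar-3-methylbut-3-en-2-yl (2E,7R)-3,7-dimethyl-8-(triethylsilyloxy)oct-2-en-1-yl ether | COc1cc(C)c(O[Si](C(C)C)(C(C)C)C(C)C)c(C[C@H](OC/C=C(\C)CCC[C@@H](C)CO[Si](CC)(CC)CC)C(C)=C)c1 | intermediate
27 | C5'-lithio derivative of 26 (not isolated) | COc1cc(C)c(O[Si](C(C)C)(C(C)C)C(C)C)c(C[C@H](OC([Li])/C=C(\C)CCC[C@@H](C)CO[Si](CC)(CC)CC)C(C)=C)c1 | intermediate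
28 | (2R,6E,8R,10E)-12-Ar-2,6,10-trimethyl-1-(triethylsilyloxy)dodeca-6,10-dien-8-ol (the (2'E,5'R,6'E,11'R)-dienol) | COc1cc(C)c(O[Si](C(C)C)(C(C)C)C(C)C)c(C/C=C(\C)C[C@@H](O)/C=C(\C)CCC[C@@H](C)CO[Si](CC)(CC)CC)c1 | intermediate
29 | 5'-O-tert-butyldimethylsilyl ether of 28 | COc1cc(C)c(O[Si](C(C)C)(C(C)C)C(C)C)c(C/C=C(\C)C[C@@H](O[Si](C)(C)C(C)(C)C)/C=C(\C)CCC[C@@H](C)CO[Si](CC)(CC)CC)c1 | intermediate
30 | 12'-alcohol: (2R,6E,8R,10E)-12-Ar-8-(tert-butyldimethylsilyloxy)-2,6,10-trimethyldodeca-6,10-dien-1-ol | COc1cc(C)c(O[Si](C(C)C)(C(C)C)C(C)C)c(C/C=C(\C)C[C@@H](O[Si](C)(C)C(C)(C)C)/C=C(\C)CCC[C@@H](C)CO)c1 | intermediate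
31 | 12'-aldehyde: (2R,6E,8R,10E)-12-Ar-8-(tert-butyldimethylsilyloxy)-2,6,10-trimethyldodeca-6,10-dienal | COc1cc(C)c(O[Si](C(C)C)(C(C)C)C(C)C)c(C/C=C(\C)C[C@@H](O[Si](C)(C)C(C)(C)C)/C=C(\C)CCC[C@@H](C)C=O)c1 | intermediate
32 | 2-methylbut-3-yn-2-ol | CC(C)(O)C#C | starting material
33 | dilithio derivative of 32 (not isolated) | [Li]C#CC(C)(C)O[Li] | intermediate
34 | 12',15'-diol with C13'≡C14' alkyne (11'R; 12'-epimers; 5'-OTBS; aryl OTIPS) | COc1cc(C)c(O[Si](C(C)C)(C(C)C)C(C)C)c(C/C=C(\C)C[C@@H](O[Si](C)(C)C(C)(C)C)/C=C(\C)CCC[C@@H](C)C(O)C#CC(C)(C)O)c1 | intermediate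
35 | (13'E)-12',15'-diol (11'R; 12'-epimers; 5'-OTBS; aryl OTIPS) | COc1cc(C)c(O[Si](C(C)C)(C(C)C)C(C)C)c(C/C=C(\C)C[C@@H](O[Si](C)(C)C(C)(C)C)/C=C(\C)CCC[C@@H](C)C(O)/C=C/C(C)(C)O)c1 | intermediate
36 | (13'E)-enone with free 15'-hydroxyl (5'-OTBS; aryl OTIPS) | COc1cc(C)c(O[Si](C(C)C)(C(C)C)C(C)C)c(C/C=C(\C)C[C@@H](O[Si](C)(C)C(C)(C)C)/C=C(\C)CCC[C@@H](C)C(=O)/C=C/C(C)(C)O)c1 | intermediate
37 | CNP0214110.1: (2'E,5'R,6'E,11'R,13'E)-5',15'-dihydroxy-12'-oxo side chain on 4-methoxy-2-methylphenol | COc1cc(C)c(O)c(C/C=C(\C)C[C@@H](O)/C=C(\C)CCC[C@@H](C)C(=O)/C=C/C(C)(C)O)c1 | target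

Total step count: 21. Longest linear sequence: 15 steps (steps 1–6 then 13–21; the branch 7–12 then 13–21 is equally long).

Steps most likely to fail

1. Step 14. Deprotonation may occur at the tertiary C2'–H, or not at all below −40 °C. The allyllithium may also collapse by the [1,2]-shift. Strain between the C3' methyl and the pseudo-equatorial CH2Ar may erode E selectivity and with it the chirality transfer. The fallback sets out from 19 and 11 and comes back at 28; it replaces the γ,γ-disubstituted allyl unit by a 2-alkynyl unit, whose propargylic OCH2 is lithiated without ambiguity. Alkyne 19 is hydroxymethylated (n-BuLi, then (CH2O)n, THF) to (7R)-7-methyl-8-(triethylsilyloxy)oct-2-yn-1-ol F1, which is converted (CBr4, PPh3, CH2Cl2, 0 °C) into {[(2R)-8-bromo-2-methyloct-6-yn-1-yl]oxy}triethylsilane F2. Alkylation of 11 with it (NaH, THF/DMF) gives the allyl propargyl ether F3. n-BuLi in THF at −78 °C brings about the [2,3]-Wittig rearrangement to the (2'E,5'R)-enynol F4 by the same envelope. NaAlH2(OCH2CH2OMe)2 followed by I2 gives the (6'Z)-7'-iodo dienol F5 by hydroxyl-directed trans-hydroalumination. Me2CuLi in Et2O at 0 °C replaces iodine by methyl with retention and gives 28.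

2. Step 11. The carboalumination may stall or place the methyl group on the terminal carbon, the Lewis-acidic aluminium reagents may strip the triethylsilyl ether, and the alanate may be hydroxymethylated incompletely. The fallback sets out from 19 and comes back at 22 without any aluminium alkyl. Alkyne 19 is hydroxymethylated as above to the alkynol (7R)-7-methyl-8-(triethylsilyloxy)oct-2-yn-1-ol F1 (the compound also used in the fallback for step 14). NaAlH2(OCH2CH2OMe)2 then I2 gives (2Z,7R)-3-iodo-7-methyl-8-(triethylsilyloxy)oct-2-en-1-ol F6, and Me2CuLi exchanges iodine for methyl with retention to give 22.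

3. Step 6. The rate difference between the enantiomers may be too small with the bulky ortho-silyloxybenzyl group next to the carbinol. The recovered alcohol would then keep some (R)-enantiomer, which would pass into the C5' epimer in step 14; at best half of the material is lost. The fallback sets out from 10 and comes back at 11 and uses both enantiomers. Oxidation with Dess–Martin periodinane gives the enone 1-Ar-3-methylbut-3-en-2-one F7. CBS reduction with (R)-2-methyl-CBS-oxazaborolidine (cat.) and catecholborane in toluene at −78 °C, with the isopropenyl group acting as the large substituent, should give the (S)-alcohol 11.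

Further compounds
F1 | step 14 | (7R)-7-methyl-8-(triethylsilyloxy)oct-2-yn-1-ol | OCC#CCCC[C@@H](C)CO[Si](CC)(CC)CC
F2 | step 14 | {[(2R)-8-bromo-2-methyloct-6-yn-1-yl]oxy}triethylsilane | BrCC#CCCC[C@@H](C)CO[Si](CC)(CC)CC
F3 | step 14 | (2'S)-1-Ar-3-methylbut-3-en-2-yl (7R)-7-methyl-8-(triethylsilyloxy)oct-2-yn-1-yl ether | COc1cc(C)c(O[Si](C(C)C)(C(C)C)C(C)C)c(C[C@H](OCC#CCCC[C@@H](C)CO[Si](CC)(CC)CC)C(C)=C)c1
F4 | step 14 | (2'E,5'R,11'R)-5'-hydroxy-12'-(triethylsilyloxy) 2'-en-6'-yne | COc1cc(C)c(O[Si](C(C)C)(C(C)C)C(C)C)c(C/C=C(\C)C[C@@H](O)C#CCCC[C@@H](C)CO[Si](CC)(CC)CC)c1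
F5 | step 14 | (2'E,5'R,6'Z,11'R)-7'-iodo-5'-hydroxy-12'-(triethylsilyloxy) 2',6'-diene | COc1cc(C)c(O[Si](C(C)C)(C(C)C)C(C)C)c(C/C=C(\C)C[C@@H](O)/C=C(\I)CCC[C@@H](C)CO[Si](CC)(CC)CC)c1
F6 | step 11 | (2Z,7R)-3-iodo-7-methyl-8-(triethylsilyloxy)oct-2-en-1-ol | OC/C=C(\I)CCC[C@@H](C)CO[Si](CC)(CC)CC
F7 | step 6 | 1-[5-methoxy-3-methyl-2-(triisopropylsilyloxy)phenyl]-3-methylbut-3-en-2-one | COc1cc(C)c(O[Si](C(C)C)(C(C)C)C(C)C)c(CC(=O)C(C)=C)c1
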